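Saturday's run ended with 75.6% of its solid substrate left and Thursday's with 90.2%, and I asked what those leftovers meant for a flask charged between them.

the same everywhere: gas phase 2.6 mM (held)

| charge | solid substrate | remark | time |
|---|---|---|---|
| Saturday's | 29 mM | run made earlier |  |
| Thursday's | 66 mM | run made earlier |  |
| flask | 44 mM |  | 50 min |

| run | time / min | target / % | solid substrate / % |
|---|---|---|---|
| Saturday's | 8.00 | 0.3 | 95.7 |
| Saturday's | 15.0 | 1.5 | 92.3 |
| Saturday's | 20.0 | 1.9 | 91.4 |
| Saturday's | 30.0 | 3.5 | 85.0 |
| Saturday's | 40.0 | 6.1 | 79.3 |
| Saturday's | 50.0 | 9.2 | 75.6 |
| Thursday's | 8.00 | 1.4 | 97.2 |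
| Thursday's | 15.0 | 1.7 | 96.8 |
| Thursday's | 20.0 | 0 | 95.1 |
| Thursday's | 30.0 | 2.0 | 93.3 |
| Thursday's | 40.0 | 4.2 | 89.0 |
| Thursday's | 50.0 | 3.3 | 90.2 |

(each reading ± 1 percentage point)

- a species is counted by the solid substrate in it: one side product B counts as two
- given per volume of solution although it is solid: solid substrate
- at the start none of the gas is dissolved
- steps that have been proposed: starting material -> side product A; starting material + target -> side product B; starting material + dissolved gas -> target; gas phase <-> dissolved gas; solid substrate <-> starting material
- at the start none of the solid substrate is in solution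

1. amount of target in percent of the solid substrate charged, at 2.5 min, 12 min and 50 min

Did the charge set how fast the solid went? In concentration, Saturday's run lost 7.08 mM and Thursday's 6.47 mM, a gap smaller than the 0.660 mM by which one Thursday reading scatters. So I carried one number, the feed, the solid substrate passing into solution per minute on average over both runs, 0.135 mM min⁻¹, zero-order in the solid.

Would it last? The new flask's charge over the feed gave a lifetime of 325 min, longer than the 50 min asked, by a factor of 6.50. I counted on solid throughout.

What did the feed make? [target] at the end read 2.67 mM on Saturday and 2.18 mM on Thursday. Their mean, 2.42 mM, is 5.51% of the new charge. For the course in time I assumed, as a rough guess of my own, that target rose with the square of time. Saturday's readings at 30.0 min and 50.0 min stood in the ratio 0.380, against 0.360 for the square. That square gave me 0.317% at 12 min and 0.0138% at 2.5 min.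

The forecast, 0.02%, 0.45% and 5.9%, held that target “does not depend on the charge”, and it stood above mine at each time .

The flask gave 0.0151%, 0.533% and 6.16%.

    starting material → side product A (k = 0.0107 min⁻¹)
    starting material + target → side product B (k = 0.0413 L mol⁻¹ min⁻¹)
    starting material + dissolved gas → target (k = 10.5 L mol⁻¹ min⁻¹)
    gas phase ⇌ dissolved gas, rate k4*(csat - [dissolved gas]) (kL = 0.476 min⁻¹)
    solid substrate ⇌ starting material, rate k5*(cs5 - [starting material]) while solid is left; crystals form when [starting material] > cs5 (solubility = 31.0 mM, k = 0.00487 min⁻¹)

The dissolution of solid substrate had 51% of its turnover behind it at 25.0 min. The feed over 50 min takes 15.4% of the charge, and 84.0% of the solid substrate stood at 50.0 min. The lifetime of 325 min is shorter than 500 min, where solid substrate stood at 0%.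

The runs are calculated with constants of no real substance, noise included.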